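## Retrosynthetic overview

1. Target 27 ⇐ silylene-bridged macrocyclic alcohol 24: acylation of the only free hydroxyl (O6), then removal of the diisopropylsilylene that masks the C2/C9 diol.
2. 24 ⇐ bromomethylbutenolide enal 22: the C6–C7 bond is made by intramolecular CrCl2 allylation. The butenolide β-carbon C7, normally an electrophilic Michael terminus, reacts as a homoenolate-type nucleophile with the C6 aldehyde. This closes the ten-membered ring, sets C6 and C7, and unveils the α-methylene lactone.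
3. 22 ⇐ alcohols 9 and 18: a mixed diisopropylsilaketal and ring-closing metathesis set the Z C1=C10 olefin; the primary TES ether is then oxidised to the Z-enal.
4. 9 ⇐ silyloxyfuran 5 + methacrolein (asymmetric vinylogous aldol, C8–C9 bond, both stereocentres); 18 ⇐ (Z)-vinyl iodide 13 + (S)-epichlorohydrin (C2 from the chiral pool, Z C4=C5 from an alkyne).
5. Ring order: butenolide first (step 2), then the temporary seven-membered dioxasilepine (step 11), then the ten-membered carbocycle last (step 13); the silepine is opened in the final step.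

Assumption: the SMILES is read as the (2S,6R,7S,8R,9R)-germacranolide with 1(10)Z,4Z olefins and a (2R)-2-methylbutanoate (germacrane numbering: C1=C10(C14), C2–OH, C3, C4(C15)=C5, C6–O-acyl, C7, C8–O-lactone, C9–OH, C11=C13, C12=O), and (R)-2-methylbutanoic acid and (S)-epichlorohydrin are bought as such.

## Route

Step 1
Reactants: 1 allyl acrylate; 2 paraformaldehyde (formaldehyde source)
Product: 3 prop-2-en-1-yl 2-(hydroxymethyl)prop-2-enoate
Conditions: (CH2O)n, DABCO (1,4-diazabicyclo[2.2.2]octane, 1 equiv), 1,4-dioxane/H2O 1:1, rt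
Reagents that add atoms: none
Why: Morita–Baylis–Hillman reaction; the amine adds to the acrylate and the resulting enolate traps formaldehyde, placing the future C13 on the α-carbon.

Step 2
Reactants: 3 prop-2-en-1-yl 2-(hydroxymethyl)prop-2-enoate
Product: 4 3-(hydroxymethyl)furan-2(5H)-one
Conditions: second-generation Grubbs catalyst (3 mol%), CH2Cl2 (0.02 M), 40 °C
Reagents that add atoms: none
Why: Ring-closing metathesis of the allyl and 1,1-disubstituted acrylate olefins closes the five-membered unsaturated lactone with loss of ethylene, and the free hydroxyl is tolerated.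

Step 3
Reactants: 4 3-(hydroxymethyl)furan-2(5H)-one
Product: 5 triethyl{[2-(triethylsilyloxy)furan-3-yl]methoxy}silane
Conditions: TESOTf (2.3 equiv), Et3N (3 equiv), Et2O, 0 °C → rt
Reagents that add atoms: triethylsilyl trifluoromethanesulfonate, CC[Si](CC)(CC)OS(=O)(=O)C(F)(F)F
Why: Soft enolisation with silyl triflate and amine aromatises the butenolide to the 2-silyloxyfuran and silylates the primary alcohol in the same operation.

Step 4
Reactants: 5 triethyl{[2-(triethylsilyloxy)furan-3-yl]methoxy}silane; 6 methacrolein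
Product: 8 (5R)-5-[(1R)-1-hydroxy-2-methylprop-2-en-1-yl]-3-(hydroxymethyl)furan-2(5H)-one, via bis-TES aldol adduct 7 (not isolated)
Conditions: Ti(OiPr)4 (20 mol%), (S)-1,1′-bi-2-naphthol (20 mol%), Et2O, −20 °C; then 1 M HCl, THF, 0 °C
Reagents that add atoms: none
Why: Catalytic asymmetric vinylogous Mukaiyama aldol reaction in which furan C5 attacks the Si face of the titanium-bound aldehyde through an open transition state that favours the threo (5R,1′R) pair; the (S)-ligand sense is assigned by analogy with titanium–binaphthol carbonyl additions and checked by Mosher analysis, the minor erythro isomer is removed by chromatography, and the acid wash cleaves both TES groups.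

Step 5
Reactants: 8 (5R)-5-[(1R)-1-hydroxy-2-methylprop-2-en-1-yl]-3-(hydroxymethyl)furan-2(5H)-one
Product: 9 (5R)-3-(bromomethyl)-5-[(1R)-1-hydroxy-2-methylprop-2-en-1-yl]furan-2(5H)-one
Conditions: NBS (1.2 equiv), Me2S (1.4 equiv), CH2Cl2, −20 → 0 °C
Reagents that add atoms: N-bromosuccinimide, O=C1CCC(=O)N1Br
Why: Corey–Kim bromination displaces the alkoxysulfonium of the primary allylic alcohol with bromide and leaves the hindered secondary alcohol and both stereocentres untouched.

Step 6
Reactants: 10 but-2-yn-1-ol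
Product: 12 (2Z)-3-iodobut-2-en-1-ol, via vinylalanate 11 (not isolated)
Conditions: NaAlH2(OCH2CH2OMe)2, THF, 0 °C → rt; then I2, −78 °C
Reagents that add atoms: iodine, II
Why: Hydroxyl-directed trans-hydroalumination of the propargylic alcohol puts aluminium on the distal carbon cis to CH2O, and iodinolysis with retention gives only the Z vinyl iodide.

Step 7
Reactants: 12 (2Z)-3-iodobut-2-en-1-ol
Product: 13 triethyl{[(2Z)-3-iodobut-2-en-1-yl]oxy}silane
Conditions: TESCl, imidazole, CH2Cl2, 0 °C
Reagents that add atoms: chlorotriethylsilane, CC[Si](Cl)(CC)CC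
Why: Standard silylation of the primary alcohol; the TES ether later serves as a latent aldehyde.

Step 8
Reactants: 13 triethyl{[(2Z)-3-iodobut-2-en-1-yl]oxy}silane; 14 (S)-epichlorohydrin
Product: 16 (2S,4Z)-1-chloro-4-methyl-6-(triethylsilyloxy)hex-4-en-2-ol, via alkenylmagnesium chloride 15 (not isolated)
Conditions: i-PrMgCl·LiCl, THF, 0 °C → rt; then CuI (10 mol%), 14, −40 → −10 °C; aq NH4Cl
Reagents that add atoms: none
Why: Iodine–magnesium exchange with retention of olefin geometry, then copper-catalysed SN2 opening of the epoxide at its CH2 terminus; the C2 stereocentre comes from the epichlorohydrin and no bond to it is touched.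

Step 9
Reactants: 16 (2S,4Z)-1-chloro-4-methyl-6-(triethylsilyloxy)hex-4-en-2-ol
Product: 18 (3S,5Z)-5-methyl-7-(triethylsilyloxy)hepta-1,5-dien-3-ol, via epoxide 17 (not isolated)
Conditions: Me3S+ I− (5 equiv), n-BuLi (5 equiv), THF, −10 °C → rt
Reagents that add atoms: trimethylsulfonium iodide, C[S+](C)C.[I-]
Why: Excess dimethylsulfonium methylide closes the chlorohydrin to the epoxide, opens it at the terminal carbon and eliminates dimethyl sulfide, giving the one-carbon-homologated allylic alcohol with C2 unchanged.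

Step 10
Reactants: 9 (5R)-3-(bromomethyl)-5-[(1R)-1-hydroxy-2-methylprop-2-en-1-yl]furan-2(5H)-one; 18 (3S,5Z)-5-methyl-7-(triethylsilyloxy)hepta-1,5-dien-3-ol
Product: 20 diisopropyl{[(1R)-1-[(2R)-4-(bromomethyl)-5-oxo-2,5-dihydrofuran-2-yl]-2-methylprop-2-en-1-yl]oxy}{[(3S,5Z)-5-methyl-7-(triethylsilyloxy)hepta-1,5-dien-3-yl]oxy}silane, via silyl triflate 19 (not isolated)
Conditions: iPr2Si(OTf)2 (1.1 equiv), 2,6-lutidine (3 equiv), CH2Cl2, −78 °C, 9 added slowly; then 18, −78 → 0 °C
Reagents that add atoms: diisopropylsilyl bis(trifluoromethanesulfonate), CC(C)[Si](C(C)C)(OS(=O)(=O)C(F)(F)F)OS(=O)(=O)C(F)(F)F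
Why: Stepwise silylation with the silyl bis-triflate (hindered alcohol first, since the mono-triflate is less reactive than the bis-triflate) gives the unsymmetrical silaketal, and 2,6-lutidine is too hindered to attack the allylic bromide.

Step 11
Reactants: 20 mixed diisopropylsilaketal
Product: 21 (4R,7S)-4-[(2R)-4-(bromomethyl)-5-oxo-2,5-dihydrofuran-2-yl]-2,2-diisopropyl-5-methyl-7-[(2Z)-2-methyl-4-(triethylsilyloxy)but-2-en-1-yl]-4,7-dihydro-1,3,2-dioxasilepine
Conditions: second-generation Hoveyda–Grubbs catalyst (10 mol%), toluene (5 mM), 80 °C, argon sparge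
Reagents that add atoms: none
Why: Temporary-silicon-tethered ring-closing metathesis joins the isopropenyl and vinyl groups inside a seven-membered ring, which can only give the Z trisubstituted C1=C10 olefin; the other olefins are trisubstituted or electron-poor and do not react.

Step 12
Reactants: 21 dioxasilepine TES ether
Product: 22 (4R,7S)-4-[(2R)-4-(bromomethyl)-5-oxo-2,5-dihydrofuran-2-yl]-2,2-diisopropyl-5-methyl-7-[(2Z)-2-methyl-4-oxobut-2-en-1-yl]-4,7-dihydro-1,3,2-dioxasilepine
Conditions: (COCl)2, DMSO, CH2Cl2, −78 → −35 °C; then iPr2NEt, −78 → −20 °C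
Reagents that add atoms: none
Why: Swern conditions oxidise a primary TES ether directly to the aldehyde (activated DMSO attacks the silyl ether oxygen) while the secondary silaketal survives, and the hindered amine at low temperature spares the allylic bromide and the Z-enal geometry.

Step 13
Reactants: 22 bromomethylbutenolide Z-enal
Product: 24 (2S,6R,7S,8R,9R)-6-hydroxy-2,9-(diisopropylsilylenedioxy)germacra-1(10)Z,4Z,11(13)-trien-8,12-olide, via allylchromium dichloride 23 (not isolated)
Conditions: CrCl2 (10 equiv), THF, 25 °C, syringe-pump addition to 2 mM; aq work-up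
Reagents that add atoms: none
Why: Proposed new method: intramolecular Nozaki–Hiyama allylation in which CrCl2 turns the bromomethylbutenolide into an allylchromium species (trivalent chromium) whose lactone β-carbon C7 adds as a homoenolate-type nucleophile to the C6 aldehyde through a closed chair transition state, closing the ten-membered ring and revealing the α-methylene lactone at once; the ring-locked allyl geometry (C8 trans to CH2Cr) with the aldehyde chain equatorial gives the anti 6R,7S pair, and bond formation on the butenolide face opposite the C8–C9 bond gives the trans lactone; the closest known reactions are intermolecular Barbier additions of 3-(bromomethyl)furan-2(5H)-one to aldehydes and CrCl2-mediated macrocyclisations of 2-(bromomethyl)enoates onto aldehydes in germacranolide synthesis.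

Step 14
Reactants: 24 silylene-bridged macrocyclic alcohol; 25 (R)-2-methylbutanoic acid
Product: 26 (2S,6R,7S,8R,9R)-6-[(2R)-2-methylbutanoyloxy]-2,9-(diisopropylsilylenedioxy)germacra-1(10)Z,4Z,11(13)-trien-8,12-olide
Conditions: N-(3-dimethylaminopropyl)-N′-ethylcarbodiimide hydrochloride (EDC·HCl, 3 equiv), 4-(dimethylamino)pyridine (0.3 equiv), CH2Cl2, 0 °C → rt
Reagents that add atoms: none
Why: Steglich esterification of the only free hydroxyl; low temperature and substoichiometric 4-(dimethylamino)pyridine limit epimerisation of the α-branched acid and lactone migration to O6.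

Step 15
Reactants: 26 silylene-bridged ester
Product: 27 (3aS,4R,5Z,8S,9Z,11R,11aR)-8,11-dihydroxy-6,10-dimethyl-3-methylidene-2-oxo-2,3,3a,4,7,8,11,11a-octahydrocyclodeca[b]furan-4-yl (2R)-2-methylbutanoate (CNP0176600.1)
Conditions: HF·pyridine, pyridine, THF, 0 °C → rt
Reagents that add atoms: none
Why: Fluoride cleaves both Si–O bonds of the silylene under buffered conditions that spare the ester, the α-methylene lactone and the allylic alcohols.

## Compound list

1 | allyl acrylate | C=CC(=O)OCC=C | starting material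
2 | paraformaldehyde (formaldehyde source) | C=O | starting material
3 | prop-2-en-1-yl 2-(hydroxymethyl)prop-2-enoate | C=C(CO)C(=O)OCC=C | intermediate
4 | 3-(hydroxymethyl)furan-2(5H)-one | O=C1OCC=C1CO | intermediate
5 | triethyl{[2-(triethylsilyloxy)furan-3-yl]methoxy}silane | CC[Si](CC)(CC)OCc1ccoc1O[Si](CC)(CC)CC | intermediate
6 | methacrolein (2-methylprop-2-enal) | CC(=C)C=O | starting material
7 | (5R)-5-[(1R)-2-methyl-1-(triethylsilyloxy)prop-2-en-1-yl]-3-[(triethylsilyloxy)methyl]furan-2(5H)-one | O=C1O[C@@H]([C@H](O[Si](CC)(CC)CC)C(C)=C)C=C1CO[Si](CC)(CC)CC | intermediate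
8 | (5R)-5-[(1R)-1-hydroxy-2-methylprop-2-en-1-yl]-3-(hydroxymethyl)furan-2(5H)-one | O=C1O[C@@H]([C@H](O)C(C)=C)C=C1CO | intermediate
9 | (5R)-3-(bromomethyl)-5-[(1R)-1-hydroxy-2-methylprop-2-en-1-yl]furan-2(5H)-one | O=C1O[C@@H]([C@H](O)C(C)=C)C=C1CBr | intermediate
10 | but-2-yn-1-ol | CC#CCO | starting material
11 | sodium [(1Z)-1-methyl-3-oxidoprop-1-en-1-yl]bis(2-methoxyethoxy)aluminate (five-membered oxaaluminacycle) | CC1=CCO[Al-]1(OCCOC)OCCOC.[Na+] | intermediate
12 | (2Z)-3-iodobut-2-en-1-ol | C/C(I)=C/CO | intermediate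
13 | triethyl{[(2Z)-3-iodobut-2-en-1-yl]oxy}silane | C/C(I)=C/CO[Si](CC)(CC)CC | intermediate
14 | (S)-epichlorohydrin, (2S)-2-(chloromethyl)oxirane | ClC[C@@H]1CO1 | starting material
15 | chlorido[(2Z)-4-(triethylsilyloxy)but-2-en-2-yl]magnesium | C/C([Mg]Cl)=C/CO[Si](CC)(CC)CC | intermediate
16 | (2S,4Z)-1-chloro-4-methyl-6-(triethylsilyloxy)hex-4-en-2-ol | ClC[C@@H](O)C/C(C)=C\CO[Si](CC)(CC)CC | intermediate
17 | (2S)-2-[(2Z)-2-methyl-4-(triethylsilyloxy)but-2-en-1-yl]oxirane | C1O[C@H]1C/C(C)=C\CO[Si](CC)(CC)CC | intermediate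
18 | (3S,5Z)-5-methyl-7-(triethylsilyloxy)hepta-1,5-dien-3-ol | C=C[C@@H](O)C/C(C)=C\CO[Si](CC)(CC)CC | intermediate
19 | {[(1R)-1-[(2R)-4-(bromomethyl)-5-oxo-2,5-dihydrofuran-2-yl]-2-methylprop-2-en-1-yl]oxy}diisopropylsilyl trifluoromethanesulfonate | O=C1O[C@@H]([C@H](O[Si](C(C)C)(C(C)C)OS(=O)(=O)C(F)(F)F)C(C)=C)C=C1CBr | intermediate
20 | diisopropyl{[(1R)-1-[(2R)-4-(bromomethyl)-5-oxo-2,5-dihydrofuran-2-yl]-2-methylprop-2-en-1-yl]oxy}{[(3S,5Z)-5-methyl-7-(triethylsilyloxy)hepta-1,5-dien-3-yl]oxy}silane | O=C1O[C@@H]([C@H](O[Si](C(C)C)(C(C)C)O[C@H](C=C)C/C(C)=C\CO[Si](CC)(CC)CC)C(C)=C)C=C1CBr | intermediate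
21 | (4R,7S)-4-[(2R)-4-(bromomethyl)-5-oxo-2,5-dihydrofuran-2-yl]-2,2-diisopropyl-5-methyl-7-[(2Z)-2-methyl-4-(triethylsilyloxy)but-2-en-1-yl]-4,7-dihydro-1,3,2-dioxasilepine | O=C1O[C@@H]([C@@H]2O[Si](C(C)C)(C(C)C)O[C@@H](C/C(C)=C\CO[Si](CC)(CC)CC)C=C2C)C=C1CBr | intermediate
22 | (4R,7S)-4-[(2R)-4-(bromomethyl)-5-oxo-2,5-dihydrofuran-2-yl]-2,2-diisopropyl-5-methyl-7-[(2Z)-2-methyl-4-oxobut-2-en-1-yl]-4,7-dihydro-1,3,2-dioxasilepine | O=C1O[C@@H]([C@@H]2O[Si](C(C)C)(C(C)C)O[C@@H](C/C(C)=C\C=O)C=C2C)C=C1CBr | intermediate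
23 | allylchromium dichloride of 22 (CH2Br replaced by CH2CrCl2, trivalent chromium) | O=C1O[C@@H]([C@@H]2O[Si](C(C)C)(C(C)C)O[C@@H](C/C(C)=C\C=O)C=C2C)C=C1C[Cr](Cl)Cl | intermediate
24 | (2S,6R,7S,8R,9R)-6-hydroxy-2,9-(diisopropylsilylenedioxy)germacra-1(10)Z,4Z,11(13)-trien-8,12-olide (trans-fused α-methylene lactone, O2 and O9 bridged by Si(iPr)2) | C=C1C(=O)O[C@@H]2[C@@H]1[C@H](O)/C=C(/C)C[C@H](O[Si]3(C(C)C)C(C)C)/C=C(/C)[C@H]2O3 | intermediate
25 | (R)-2-methylbutanoic acid | CC[C@@H](C)C(=O)O | starting material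
26 | (2S,6R,7S,8R,9R)-6-[(2R)-2-methylbutanoyloxy]-2,9-(diisopropylsilylenedioxy)germacra-1(10)Z,4Z,11(13)-trien-8,12-olide | C=C1C(=O)O[C@@H]2[C@@H]1[C@H](OC(=O)[C@H](C)CC)/C=C(/C)C[C@H](O[Si]3(C(C)C)C(C)C)/C=C(/C)[C@H]2O3 | intermediate
27 | (3aS,4R,5Z,8S,9Z,11R,11aR)-8,11-dihydroxy-6,10-dimethyl-3-methylidene-2-oxo-2,3,3a,4,7,8,11,11a-octahydrocyclodeca[b]furan-4-yl (2R)-2-methylbutanoate | C=C1C(=O)O[C@@H]2[C@@H]1[C@H](OC(=O)[C@H](C)CC)/C=C(/C)C[C@H](O)/C=C(/C)[C@H]2O | target

## Step count and risks

Total step count: 15. Longest linear sequence: 11 steps (1–5, then 10–15); the other branch (6–9, then 10–15) is 10 steps.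

Three steps most likely to fail:

**Step 13 (macrocyclisation).** The silylene bridge forces C8 and C3 onto opposite faces of the seven-membered ring, so the ten-membered ring must close across a strained bicyclic transition state. Facial selectivity at C7 and oligomerisation are further unknowns. The fallback removes the tether before ring closure. It sets out from 21: HF·pyridine strips the silylene and the primary TES group to give the bromo triol F1, and TESOTf/2,6-lutidine gives the tris-TES ether F2. Swern oxidation of the primary TES ether gives the open-chain enal F3, and CrCl2 under high dilution closes it to the bis-TES macrocyclic alcohol F4. Esterification with 25 gives the bis-TES ester F5, and HF·pyridine removes both TES groups, so the fallback comes back to the route at 27.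

**Step 4 (asymmetric vinylogous aldol).** Titanium–binaphthol catalysis may give only modest threo selectivity or enantioselectivity with an α-branched enal, and the silyloxymethyl group on the furan could ionise.

**Step 11 (tethered metathesis).** The ring closure makes a trisubstituted olefin flanked by two branched carbinol carbons and may stall. The fallback reverses the order of ring formation. It sets out from 20: Swern oxidation gives the open-chain diene enal F6, and CrCl2 cyclisation through the still-flexible silaketal gives the eleven-membered macrocyclic alcohol F7. Transannular ring-closing metathesis with second-generation Hoveyda–Grubbs catalyst then joins the isopropenyl and vinyl groups, now held close together, and the fallback comes back to the route at 24.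

Further compounds

F1 | step 13 | (5R)-3-(bromomethyl)-5-[(1R,2Z,4S,6Z)-1,4,8-trihydroxy-2,6-dimethylocta-2,6-dien-1-yl]furan-2(5H)-one | O=C1O[C@@H]([C@H](O)/C(C)=C\[C@@H](O)C/C(C)=C\CO)C=C1CBr
F2 | step 13 | tris(triethylsilyl) ether of F1 | O=C1O[C@@H]([C@H](O[Si](CC)(CC)CC)/C(C)=C\[C@@H](O[Si](CC)(CC)CC)C/C(C)=C\CO[Si](CC)(CC)CC)C=C1CBr
F3 | step 13 | (2Z,5S,6Z,8R)-8-[(2R)-4-(bromomethyl)-5-oxo-2,5-dihydrofuran-2-yl]-3,7-dimethyl-5,8-bis(triethylsilyloxy)octa-2,6-dienal | O=C1O[C@@H]([C@H](O[Si](CC)(CC)CC)/C(C)=C\[C@@H](O[Si](CC)(CC)CC)C/C(C)=C\C=O)C=C1CBr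
F4 | step 13 | (2S,6R,7S,8R,9R)-6-hydroxy-2,9-bis(triethylsilyloxy)germacra-1(10)Z,4Z,11(13)-trien-8,12-olide | C=C1C(=O)O[C@@H]2[C@@H]1[C@H](O)/C=C(/C)C[C@H](O[Si](CC)(CC)CC)/C=C(/C)[C@H]2O[Si](CC)(CC)CC
F5 | step 13 | (2S,6R,7S,8R,9R)-6-[(2R)-2-methylbutanoyloxy]-2,9-bis(triethylsilyloxy)germacra-1(10)Z,4Z,11(13)-trien-8,12-olide | C=C1C(=O)O[C@@H]2[C@@H]1[C@H](OC(=O)[C@H](C)CC)/C=C(/C)C[C@H](O[Si](CC)(CC)CC)/C=C(/C)[C@H]2O[Si](CC)(CC)CC
F6 | step 11 | diisopropyl{[(1R)-1-[(2R)-4-(bromomethyl)-5-oxo-2,5-dihydrofuran-2-yl]-2-methylprop-2-en-1-yl]oxy}{[(3S,5Z)-5-methyl-7-oxohepta-1,5-dien-3-yl]oxy}silane | O=C1O[C@@H]([C@H](O[Si](C(C)C)(C(C)C)O[C@H](C=C)C/C(C)=C\C=O)C(C)=C)C=C1CBr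
F7 | step 11 | eleven-membered silaketal-bridged macrocycle: trans-fused α-methylene lactone with 6R-hydroxyl, 4Z olefin, C2 (S) bearing vinyl and C9 (R) bearing isopropenyl, O2 and O9 linked through Si(iPr)2 | C=C1C(=O)O[C@@H]2[C@@H]1[C@H](O)/C=C(/C)C[C@@H](C=C)O[Si](C(C)C)(C(C)C)O[C@@H]2C(C)=C
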